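**Plan**

1. Retrosynthesis: cut the aliphatic ester C–O bond (propan-2-yl oxygen to butanoate C1), then the ArCH2–C(=O) bond of the keto side chain, then the benzoate C–O bond to the butanoate carbinol. In the arylpropanol, cut ring bonds C1–C6 and C4–C5 of the resorcinol back to an open-chain enone and malonate.
2. Enabling feature: the 3,5-dihydroxyphenyl ring has oxygen on C3 and C5 and its only carbon substituent, the (R)-2-oxypropyl chain, on C1, meta to both. That is the 1,3-dione/5-alkyl pattern obtained when a malonate (two ring carbons) is annulated onto a 3-alken-2-one (four ring carbons).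
3. Forward, alcohol half: methyl (R)-3-hydroxybutanoate → benzyl ether → aldehyde → (E)-enone → Michael–Claisen annulation (the only ring formed in the route) → aromatisation → decarboxylation → protecting-group exchange.
4. Forward, acid half: orsellinic acid is esterified with (S)-pent-4-en-2-ol (Mitsunobu), benzylated, acylated at its benzylic methyl with the Weinreb amide made from the same benzyl ether, and the alkene is cut to the carboxylic acid. Esterification with the arylpropanol and one hydrogenolysis finish the synthesis.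
5. Stereochemistry: the carbinol centres of the arylpropanol and of the keto side chain come unchanged from methyl (R)-3-hydroxybutanoate. The butanoate centre comes from (S)-pent-4-en-2-ol by Mitsunobu inversion. No stereocentre depends on a selective reaction.

Key step: step 4

Remark: diones 9 and 10 are drawn as keto forms; they will exist as enol tautomers and as epimer mixtures at the ring CH centres, which is immaterial because these centres become aromatic in step 5.

**Route**

Step 1
Reactants: 1 methyl (R)-3-hydroxybutanoate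
Product: 2 methyl (3R)-3-(benzyloxy)butanoate
Conditions: BnOC(=NH)CCl3, TfOH (cat.), cyclohexane/CH2Cl2, rt
Reagents that add atoms: benzyl 2,2,2-trichloroacetimidate, ClC(Cl)(Cl)C(=N)OCc1ccccc1
Why: Acid-catalysed O-benzylation with the trichloroacetimidate avoids the retro-aldol and β-elimination that a basic Williamson etherification would cause in a β-hydroxy ester, and it does not touch the stereocentre.

Step 2
Reactants: 2 methyl (3R)-3-(benzyloxy)butanoate
Product: 4 (3R)-3-(benzyloxy)butanal, via aluminium hemiacetal 3 (not isolated)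
Conditions: i-Bu2AlH, CH2Cl2, −78 °C; then MeOH, aq. KNaC4H4O6
Reagents that add atoms: none
Why: Partial ester reduction with i-Bu2AlH at −78 °C stops at the tetrahedral aluminium hemiacetal, which releases the aldehyde only on aqueous quench, and the β-benzyloxy centre is remote from the reacting carbon.

Step 3
Reactants: 4 (3R)-3-(benzyloxy)butanal; 5 1-(triphenylphosphoranylidene)propan-2-one
Product: 6 (3E,6R)-6-(benzyloxy)hept-3-en-2-one
Conditions: CH2Cl2, reflux
Reagents that add atoms: none
Why: Wittig olefination with a stabilised acyl ylide should give the (E)-enone and is mild enough not to eliminate the β-benzyloxy group of the aldehyde.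

Step 4
Reactants: 6 (3E,6R)-6-(benzyloxy)hept-3-en-2-one; 7 dimethyl malonate
Product: 9 methyl 6-[(2R)-2-(benzyloxy)propyl]-2,4-dioxocyclohexane-1-carboxylate, via Michael adduct 8 (not isolated)
Conditions: NaOMe (1.1 equiv), MeOH, 0 °C to rt, then reflux; then aq. HCl, 0 °C
Reagents that add atoms: none
Why: Methoxide generates sodium dimethyl malonate, which adds in a Michael reaction to C4 (the β-carbon) of enone 6 to give adduct 8; proton exchange then produces the terminal methyl-ketone enolate, whose carbon attacks one malonate ester in a Claisen (Dieckmann-type) condensation, expels methoxide and is drained as the stabilised sodium enolate of the cyclic 1,3-dione until acid releases 9. The closest known reaction type is the classical malonate/3-alken-2-one annulation to 5-substituted cyclohexane-1,3-diones. The single ring closes in the 6-(enolendo)-exo-trig mode, the only strain-free option because attack by the internal enolate or by the malonate carbon would need a four-membered ring, and both ester groups lead to the same constitution. No lasting stereocentre is made: ring centres C1 and C6 form as epimer mixtures that become sp2 in step 5, and the (R)-carbinol carbon has no acidic hydrogen and is not involved. The step needs conjugate addition to outrun γ-deprotonation of the enone with vinylogous loss of benzyl oxide, which the soft malonate anion, the poor alkoxide leaving group and the 0 °C addition period before heating should secure; once 8 has formed, the benzyloxy group is no longer β to any acidic position.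

Step 5
Reactants: 9 methyl 6-[(2R)-2-(benzyloxy)propyl]-2,4-dioxocyclohexane-1-carboxylate
Product: 11 methyl 6-[(2R)-2-(benzyloxy)propyl]-2,4-dihydroxybenzoate, via 3-bromo dione 10 (not isolated)
Conditions: Br2 (1 equiv), DMF, 0 °C, then 80 °C
Reagents that add atoms: none
Why: Bromination of the dione enol at C3, HBr-mediated bromine migration and thermal dehydrobromination in DMF is the classical halogenation–dehydrohalogenation aromatisation of dihydroresorcylates, and the alkyl benzyl ether and the ester are inert to bromine and HBr under these conditions.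

Step 6
Reactants: 11 methyl 6-[(2R)-2-(benzyloxy)propyl]-2,4-dihydroxybenzoate
Product: 13 5-[(2R)-2-(benzyloxy)propyl]benzene-1,3-diol, via free resorcylic acid 12 (not isolated)
Conditions: aq. NaOH, MeOH, reflux (N2); then aq. HCl, 60 °C
Reagents that add atoms: none
Why: Saponification followed by protodecarboxylation of the 2,4-dihydroxybenzoic acid (ipso protonation assisted by the ortho and para hydroxyls) is the standard removal of a resorcylate ester group, and the benzyl ether withstands both hot base and dilute acid.

Step 7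
Reactants: 13 5-[(2R)-2-(benzyloxy)propyl]benzene-1,3-diol
Product: 14 5-[(2R)-2-hydroxypropyl]benzene-1,3-diol
Conditions: H2 (1 atm), 10% Pd/C, MeOH, rt
Reagents that add atoms: none
Why: Hydrogenolysis on Pd/C removes the alkyl benzyl ether, which was kept until now because it reliably survives methoxide, HBr in hot DMF and hot NaOH, and leaves the resorcinol ring and the homobenzylic C–O bond intact.

Step 8
Reactants: 14 5-[(2R)-2-hydroxypropyl]benzene-1,3-diol
Product: 15 (2R)-1-[3,5-bis(benzyloxy)phenyl]propan-2-ol
Conditions: BnBr (2.1 equiv), K2CO3, acetone, reflux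
Reagents that add atoms: benzyl bromide, BrCc1ccccc1
Why: In this Williamson etherification K2CO3 deprotonates only the phenols and not the far less acidic secondary alcohol, so both aryl benzyl ethers should form chemoselectively and the carbinol stays free for step 15.

Step 9
Reactants: 2 methyl (3R)-3-(benzyloxy)butanoate
Product: 16 (3R)-3-(benzyloxy)-N-methoxy-N-methylbutanamide
Conditions: MeNH(OMe)·HCl, i-PrMgCl, THF, −20 to 0 °C
Reagents that add atoms: N,O-dimethylhydroxylamine hydrochloride, CNOC.Cl
Why: Aminolysis of the ester by the chloromagnesium amide of N,O-dimethylhydroxylamine (Weinreb amide formation) is fast at low temperature, where the β-benzyloxy group does not eliminate.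

Step 10
Reactants: 17 orsellinic acid (2,4-dihydroxy-6-methylbenzoic acid); 18 (S)-pent-4-en-2-ol
Product: 19 (2R)-pent-4-en-2-yl 2,4-dihydroxy-6-methylbenzoate
Conditions: P(3-ClC6H4)3, DIAD, toluene, 0 °C to rt
Reagents that add atoms: none
Why: Mitsunobu esterification proceeds by SN2 attack of the carboxylate on the alkoxyphosphonium ion with inversion, turning the (S)-alcohol into the (R)-ester, and the carboxylic acid is so much more acidic than the phenols that phenol O-alkylation should be suppressed, the more so with the electron-poor triarylphosphine.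

Step 11
Reactants: 19 (2R)-pent-4-en-2-yl 2,4-dihydroxy-6-methylbenzoate
Product: 20 (2R)-pent-4-en-2-yl 2,4-bis(benzyloxy)-6-methylbenzoate
Conditions: BnBr (2.5 equiv), K2CO3, DMF, 60 °C
Reagents that add atoms: benzyl bromide, BrCc1ccccc1
Why: Williamson etherification of both phenols (the hydrogen-bonded ortho phenol needs DMF and warming) gives ethers that tolerate the amide base of step 12 and leave by hydrogenolysis at the end.

Step 12
Reactants: 20 (2R)-pent-4-en-2-yl 2,4-bis(benzyloxy)-6-methylbenzoate; 16 (3R)-3-(benzyloxy)-N-methoxy-N-methylbutanamide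
Product: 23 (2R)-pent-4-en-2-yl 2,4-bis(benzyloxy)-6-[(4R)-4-(benzyloxy)-2-oxopentyl]benzoate, via benzylic lithium species 21 (not isolated), via lithium tetrahedral adduct 22 (not isolated)
Conditions: LiN(i-Pr)2 (2 equiv), THF, −78 °C; then 16; then aq. NH4Cl, −78 °C
Reagents that add atoms: none
Why: Lateral deprotonation of the ortho-toluate gives a stabilised benzylic anion that is acylated by the Weinreb amide through a chelated tetrahedral adduct which collapses only on quench, so neither over-addition nor enolate attack on the hindered secondary ester (isocoumarin formation) should occur.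

Step 13
Reactants: 23 (2R)-pent-4-en-2-yl 2,4-bis(benzyloxy)-6-[(4R)-4-(benzyloxy)-2-oxopentyl]benzoate
Product: 25 (2R)-4-oxobutan-2-yl 2,4-bis(benzyloxy)-6-[(4R)-4-(benzyloxy)-2-oxopentyl]benzoate, via vicinal diol 24 (not isolated)
Conditions: OsO4 (cat.), NaIO4, 2,6-lutidine, dioxane/H2O, rt
Reagents that add atoms: osmium tetroxide, O=[Os](=O)(=O)=O; sodium periodate (reoxidant), [Na+].[O-]I(=O)(=O)=O
Why: Lemieux–Johnson oxidation (catalytic dihydroxylation, then periodate cleavage of the diol) cuts only the terminal alkene in a lutidine-buffered medium and leaves the ketone, the ester and the benzyl ethers alone.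

Step 14
Reactants: 25 (2R)-4-oxobutan-2-yl 2,4-bis(benzyloxy)-6-[(4R)-4-(benzyloxy)-2-oxopentyl]benzoate
Product: 26 (3R)-3-({2,4-bis(benzyloxy)-6-[(4R)-4-(benzyloxy)-2-oxopentyl]benzoyl}oxy)butanoic acid
Conditions: NaClO2, NaH2PO4, 2-methyl-2-butene, t-BuOH/H2O, 0 °C to rt
Reagents that add atoms: sodium chlorite, [Na+].[O-]Cl=O
Why: Pinnick oxidation by chlorous acid in a weakly acidic buffer converts the aldehyde to the acid without a basic medium that could eliminate the β-aroyloxy group, while the alkene scavenger protects the electron-rich arenes from hypochlorous acid.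

Step 15
Reactants: 26 (3R)-3-({2,4-bis(benzyloxy)-6-[(4R)-4-(benzyloxy)-2-oxopentyl]benzoyl}oxy)butanoic acid; 15 (2R)-1-[3,5-bis(benzyloxy)phenyl]propan-2-ol
Product: 27 (2R)-1-[3,5-bis(benzyloxy)phenyl]propan-2-yl (3R)-3-({2,4-bis(benzyloxy)-6-[(4R)-4-(benzyloxy)-2-oxopentyl]benzoyl}oxy)butanoate
Conditions: DCC, DMAP (cat.), CH2Cl2, 0 °C to rt
Reagents that add atoms: none
Why: Steglich esterification through the O-acylisourea and acylpyridinium ion acylates the secondary alcohol with retention at both carbinol centres, and low temperature with only catalytic DMAP should keep β-elimination of the aroate from the activated acid in check.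

Step 16
Reactants: 27 (2R)-1-[3,5-bis(benzyloxy)phenyl]propan-2-yl (3R)-3-({2,4-bis(benzyloxy)-6-[(4R)-4-(benzyloxy)-2-oxopentyl]benzoyl}oxy)butanoate
Product: 28 Hansforester K
Conditions: H2 (1 atm), 10% Pd/C, EtOAc/MeOH, rt
Reagents that add atoms: none
Why: Hydrogenolysis of the five benzyl ethers on Pd/C under neutral conditions should release the four phenols and the side-chain alcohol while the dialkyl ketone, both esters and the non-benzylic C–O bonds are untouched.

**Compound list**

1 | methyl (R)-3-hydroxybutanoate | C[C@@H](O)CC(=O)OC | starting material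
2 | methyl (3R)-3-(benzyloxy)butanoate | C[C@@H](OCc1ccccc1)CC(=O)OC | intermediate
3 | [(3R)-3-(benzyloxy)-1-methoxybutoxy]bis(2-methylpropyl)alumane (aluminium hemiacetal, hemiacetal carbon unassigned) | C[C@@H](OCc1ccccc1)CC(OC)O[Al](CC(C)C)CC(C)C | intermediate
4 | (3R)-3-(benzyloxy)butanal | C[C@@H](OCc1ccccc1)CC=O | intermediate
5 | 1-(triphenylphosphoranylidene)propan-2-one | CC(=O)C=P(c1ccccc1)(c1ccccc1)c1ccccc1 | starting material
6 | (3E,6R)-6-(benzyloxy)hept-3-en-2-one | CC(=O)/C=C/C[C@@H](C)OCc1ccccc1 | intermediate
7 | dimethyl malonate | COC(=O)CC(=O)OC | starting material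
8 | dimethyl 2-[(2R)-2-(benzyloxy)-6-oxoheptan-4-yl]propanedioate (C4 epimers) | COC(=O)C(C(=O)OC)C(CC(C)=O)C[C@@H](C)OCc1ccccc1 | intermediate
9 | methyl 6-[(2R)-2-(benzyloxy)propyl]-2,4-dioxocyclohexane-1-carboxylate (ring epimers, enol tautomers) | COC(=O)C1C(=O)CC(=O)CC1C[C@@H](C)OCc1ccccc1 | intermediate
10 | methyl 6-[(2R)-2-(benzyloxy)propyl]-3-bromo-2,4-dioxocyclohexane-1-carboxylate (ring epimers) | COC(=O)C1C(=O)C(Br)C(=O)CC1C[C@@H](C)OCc1ccccc1 | intermediate
11 | methyl 6-[(2R)-2-(benzyloxy)propyl]-2,4-dihydroxybenzoate | COC(=O)c1c(O)cc(O)cc1C[C@@H](C)OCc1ccccc1 | intermediate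
12 | 6-[(2R)-2-(benzyloxy)propyl]-2,4-dihydroxybenzoic acid | OC(=O)c1c(O)cc(O)cc1C[C@@H](C)OCc1ccccc1 | intermediate
13 | 5-[(2R)-2-(benzyloxy)propyl]benzene-1,3-diol | C[C@H](Cc1cc(O)cc(O)c1)OCc1ccccc1 | intermediate
14 | 5-[(2R)-2-hydroxypropyl]benzene-1,3-diol | C[C@H](Cc1cc(O)cc(O)c1)O | intermediate
15 | (2R)-1-[3,5-bis(benzyloxy)phenyl]propan-2-ol | C[C@H](Cc1cc(OCc2ccccc2)cc(OCc2ccccc2)c1)O | intermediate
16 | (3R)-3-(benzyloxy)-N-methoxy-N-methylbutanamide | C[C@@H](OCc1ccccc1)CC(=O)N(C)OC | intermediate
17 | orsellinic acid (2,4-dihydroxy-6-methylbenzoic acid) | Cc1cc(O)cc(O)c1C(=O)O | starting material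
18 | (S)-pent-4-en-2-ol | C[C@H](O)CC=C | starting material
19 | (2R)-pent-4-en-2-yl 2,4-dihydroxy-6-methylbenzoate | C[C@H](CC=C)OC(=O)c1c(O)cc(O)cc1C | intermediate
20 | (2R)-pent-4-en-2-yl 2,4-bis(benzyloxy)-6-methylbenzoate | C[C@H](CC=C)OC(=O)c1c(OCc2ccccc2)cc(OCc2ccccc2)cc1C | intermediate
21 | (2R)-pent-4-en-2-yl 2,4-bis(benzyloxy)-6-(lithiomethyl)benzoate | C[C@H](CC=C)OC(=O)c1c(OCc2ccccc2)cc(OCc2ccccc2)cc1C[Li] | intermediate
22 | lithium alkoxide of the N-methoxy-N-methyl hemiaminal formed from 21 and 16 (hemiaminal carbon unassigned) | C[C@H](CC=C)OC(=O)c1c(OCc2ccccc2)cc(OCc2ccccc2)cc1CC(O[Li])(N(C)OC)C[C@@H](C)OCc1ccccc1 | intermediate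
23 | (2R)-pent-4-en-2-yl 2,4-bis(benzyloxy)-6-[(4R)-4-(benzyloxy)-2-oxopentyl]benzoate | C[C@H](CC=C)OC(=O)c1c(OCc2ccccc2)cc(OCc2ccccc2)cc1CC(=O)C[C@@H](C)OCc1ccccc1 | intermediate
24 | (2R)-4,5-dihydroxypentan-2-yl 2,4-bis(benzyloxy)-6-[(4R)-4-(benzyloxy)-2-oxopentyl]benzoate (C4 epimers) | C[C@H](CC(O)CO)OC(=O)c1c(OCc2ccccc2)cc(OCc2ccccc2)cc1CC(=O)C[C@@H](C)OCc1ccccc1 | intermediate
25 | (2R)-4-oxobutan-2-yl 2,4-bis(benzyloxy)-6-[(4R)-4-(benzyloxy)-2-oxopentyl]benzoate | C[C@H](CC=O)OC(=O)c1c(OCc2ccccc2)cc(OCc2ccccc2)cc1CC(=O)C[C@@H](C)OCc1ccccc1 | intermediate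
26 | (3R)-3-({2,4-bis(benzyloxy)-6-[(4R)-4-(benzyloxy)-2-oxopentyl]benzoyl}oxy)butanoic acid | C[C@H](CC(=O)O)OC(=O)c1c(OCc2ccccc2)cc(OCc2ccccc2)cc1CC(=O)C[C@@H](C)OCc1ccccc1 | intermediate
27 | (2R)-1-[3,5-bis(benzyloxy)phenyl]propan-2-yl (3R)-3-({2,4-bis(benzyloxy)-6-[(4R)-4-(benzyloxy)-2-oxopentyl]benzoyl}oxy)butanoate | C[C@H](Cc1cc(OCc2ccccc2)cc(OCc2ccccc2)c1)OC(=O)C[C@@H](C)OC(=O)c1c(OCc2ccccc2)cc(OCc2ccccc2)cc1CC(=O)C[C@@H](C)OCc1ccccc1 | intermediate
28 | Hansforester K, (2R)-1-(3,5-dihydroxyphenyl)propan-2-yl (3R)-3-({2,4-dihydroxy-6-[(4R)-4-hydroxy-2-oxopentyl]benzoyl}oxy)butanoate | C[C@H](Cc1cc(O)cc(O)c1)OC(=O)C[C@@H](C)OC(=O)c1c(O)cc(O)cc1CC(=O)C[C@@H](C)O | target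

**Step count and risks**

Total: 16 steps. Longest linear sequence: 10 steps (steps 1, 2, 3, 4, 5, 6, 7, 8, 15, 16 from compound 1).

Steps most likely to fail:

Step 12. The benzylic anion may take a proton from the α-methylene of amide 16 instead of adding to it, which returns 20 and lets the amide enolate lose benzyl oxide. Fallback: from 20, the same anion 21 is treated at −78 °C with aldehyde 4, which is far more electrophilic than the amide, and the mixture is quenched cold with acetic acid before the alkoxide can close onto the hindered ester. This should give (2R)-pent-4-en-2-yl 2,4-bis(benzyloxy)-6-[(4R)-4-(benzyloxy)-2-hydroxypentyl]benzoate F1 as a mixture of carbinol epimers. Dess–Martin oxidation (NaHCO3, CH2Cl2) removes the new stereocentre and comes back to the route at 23.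

Step 15. Activation of acid 26 at its carbonyl may trigger β-elimination of the aroate (E1cB), so that a crotonate ester of 15 forms and the benzoate is lost. Fallback: the ester is made by carboxylate alkylation, so the acid is never activated. From 15, a Mitsunobu reaction with 4-nitrobenzoic acid (PPh3, DIAD) gives (2S)-1-[3,5-bis(benzyloxy)phenyl]propan-2-yl 4-nitrobenzoate F2 with inversion. Methanolysis (K2CO3, MeOH) gives (2S)-1-[3,5-bis(benzyloxy)phenyl]propan-2-ol F3. A second Mitsunobu reaction of F3 with acid 26 inverts the centre back to (R) and comes back to the route at 27.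

Step 5. Bromine regenerated from HBr and the bromo dione may brominate the electron-rich aromatic ring further, and dehydrobromination may stay incomplete, so that mixtures of ring-brominated and non-aromatised material result. Fallback: oxidative aromatisation without a bromo dione. From 9, iodine in refluxing methanol should give methyl 6-[(2R)-2-(benzyloxy)propyl]-2-hydroxy-4-methoxybenzoate F4. Aqueous NaOH and then acid give 6-[(2R)-2-(benzyloxy)propyl]-2-hydroxy-4-methoxybenzoic acid F5, which is not isolated and loses CO2 on warming to give 3-[(2R)-2-(benzyloxy)propyl]-5-methoxyphenol F6. BBr3 (CH2Cl2, −78 to 0 °C) cleaves the methyl ether and the benzyl ether together and comes back to the route at triol 14.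

**Further compounds**

F1 | step 12 | (2R)-pent-4-en-2-yl 2,4-bis(benzyloxy)-6-[(4R)-4-(benzyloxy)-2-hydroxypentyl]benzoate (carbinol epimers) | C[C@H](CC=C)OC(=O)c1c(OCc2ccccc2)cc(OCc2ccccc2)cc1CC(O)C[C@@H](C)OCc1ccccc1
F2 | step 15 | (2S)-1-[3,5-bis(benzyloxy)phenyl]propan-2-yl 4-nitrobenzoate | C[C@@H](Cc1cc(OCc2ccccc2)cc(OCc2ccccc2)c1)OC(=O)c1ccc(cc1)[N+](=O)[O-]
F3 | step 15 | (2S)-1-[3,5-bis(benzyloxy)phenyl]propan-2-ol | C[C@@H](Cc1cc(OCc2ccccc2)cc(OCc2ccccc2)c1)O
F4 | step 5 | methyl 6-[(2R)-2-(benzyloxy)propyl]-2-hydroxy-4-methoxybenzoate | COC(=O)c1c(O)cc(OC)cc1C[C@@H](C)OCc1ccccc1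
F5 | step 5 | 6-[(2R)-2-(benzyloxy)propyl]-2-hydroxy-4-methoxybenzoic acid | OC(=O)c1c(O)cc(OC)cc1C[C@@H](C)OCc1ccccc1
F6 | step 5 | 3-[(2R)-2-(benzyloxy)propyl]-5-methoxyphenol | C[C@H](Cc1cc(O)cc(OC)c1)OCc1ccccc1
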